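**Retrosynthetic overview**
1. Compound flow: 1 + 2 → (3) → 4; 4 + 5 → (6, 7, 8, 9) → 10; 10 → 11 (target). There is one ring, the 27-membered lactone, and it is formed last.
2. Ring formation (C1–O acyl bond): the free, unprotected ω-hydroxy keto acid 10 is closed through a serine acyl-enzyme (lipase). This is the same acyl-transfer event as the presumed thioesterase-type off-loading of the ω-hydroxy-(ω-4)-oxo C26 acyl thioester in the termite, run under ring–chain equilibrium control instead of stoichiometric activation.
3. Seco acid 10 is cut at C11–C12 (Cu-catalysed sp3–sp3 coupling onto the unprotected bromo-carboxylate of 5) and at C21–C22 (alkylation of 6-lithiodihydropyran, a masked 5-hydroxypentanoyl anion, with 2).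
4. The dihydropyran enol ether carries both the C22 ketone and the C26 hydroxyl through the organometallic steps and is released by the acid work-up of step 2, so there are no protecting-group or redox steps.

Assumption: the target has no stereocentre (it is achiral), so there is only one stereoisomer to make; the presumed biosynthesis is taken to be lactonisation of the ω-hydroxy acyl thioester.

**Route**

Step 1
Reactants: 1 3,4-dihydro-2H-pyran; 2 1,10-dibromodecane (4 equiv, excess recovered)
Product: 4 6-(10-bromodecyl)-3,4-dihydro-2H-pyran, via 6-lithio-3,4-dihydro-2H-pyran 3 (not isolated)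
Conditions: t-BuLi (0.95 equiv), THF/pentane, −78 → 0 °C; then cannulate into 2 (4 equiv), THF/DMPU, −78 °C → rt; Et3N-deactivated SiO2
Reagents that add atoms: none
Why: α-lithiation of the cyclic enol ether gives a vinyllithium that acts as a masked 5-hydroxypentanoyl anion and is alkylated by SN2 on the primary bromide, with excess dibromide suppressing double alkylation; no stereocentre is formed.

Step 2
Reactants: 4 6-(10-bromodecyl)-3,4-dihydro-2H-pyran (1.2 equiv); 5 11-bromoundecanoic acid
Product: 10 26-hydroxy-22-oxohexacosanoic acid, via [10-(3,4-dihydro-2H-pyran-6-yl)decyl]magnesium bromide 6 (not isolated), via chloromagnesium 11-bromoundecanoate 7 (not isolated), via chloromagnesium 21-(3,4-dihydro-2H-pyran-6-yl)henicosanoate 8 (not isolated), via 21-(3,4-dihydro-2H-pyran-6-yl)henicosanoic acid 9 (not isolated)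
Conditions: (a) 4, Mg (I2-activated), THF, 40 °C; (b) 5, MeMgCl (1.0 equiv), THF, −20 °C; (c) add (a) to (b), Li2CuCl4 (3 mol %), THF, −20 → 0 °C; (d) 1 M HCl, THF/H2O, rt, 2 h; recrystallise
Reagents that add atoms: water, O
Why: Kochi-type copper-catalysed Grignard–alkyl bromide coupling joins C11–C12 on the halomagnesium carboxylate (inert to RMgX at −20 °C, while the enol ether tolerates the basic medium), and the acidic work-up frees the acid and hydrolyses the enol ether (Markovnikov hydration, then hemiketal opening) to the δ-hydroxy ketone; no stereocentre is formed.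

Step 3
Reactants: 10 26-hydroxy-22-oxohexacosanoic acid
Product: 11 22-keto-26-hexacosanolide (target)
Conditions: Novozym 435 (immobilised Candida antarctica lipase B, 100 wt %), 4 Å MS, toluene, 2 mM, 65 °C, 48–72 h; filter, SiO2
Reagents that add atoms: none
Why: Lipase-catalysed macrolactonisation (serine-hydrolase acyl transfer), in which the enzyme forms its Ser-O-acyl intermediate from the free acid and the primary ω-OH of the mainly open-chain δ-hydroxy ketone closes the strain-free 27-membered ring, while at 2 mM the enzyme-mediated ring–chain equilibrium returns linear and cyclic oligomers to the monolactone as the sieves take up water; the ketone is untouched and no stereocentre is formed.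

**Compound list**
1 | 3,4-dihydro-2H-pyran | C1=COCCC1 | starting material
2 | 1,10-dibromodecane | BrCCCCCCCCCCBr | starting material
3 | 6-lithio-3,4-dihydro-2H-pyran | [Li]C1=CCCCO1 | intermediate (not isolated)
4 | 6-(10-bromodecyl)-3,4-dihydro-2H-pyran | BrCCCCCCCCCCC1=CCCCO1 | intermediate
5 | 11-bromoundecanoic acid | OC(=O)CCCCCCCCCCBr | starting material
6 | [10-(3,4-dihydro-2H-pyran-6-yl)decyl]magnesium bromide | Br[Mg]CCCCCCCCCCC1=CCCCO1 | intermediate (not isolated)
7 | chloromagnesium 11-bromoundecanoate | Cl[Mg]OC(=O)CCCCCCCCCCBr | intermediate (not isolated)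
8 | chloromagnesium 21-(3,4-dihydro-2H-pyran-6-yl)henicosanoate | Cl[Mg]OC(=O)CCCCCCCCCCCCCCCCCCCCC1=CCCCO1 | intermediate (not isolated)
9 | 21-(3,4-dihydro-2H-pyran-6-yl)henicosanoic acid | OC(=O)CCCCCCCCCCCCCCCCCCCCC1=CCCCO1 | intermediate (not isolated)
10 | 26-hydroxy-22-oxohexacosanoic acid (seco acid; achiral) | OC(=O)CCCCCCCCCCCCCCCCCCCCC(=O)CCCCO | intermediate
11 | 22-keto-26-hexacosanolide (achiral) | O=C1CCCCCCCCCCCCCCCCCCCCC(=O)OCCCC1 | target

**Totals**
Total step count: 3. Longest linear sequence: 3 (1 → 4 → 10 → 11).

**Steps most likely to fail, with fallbacks**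

Step 3 (most at risk: diolide and oligomers, or slow turnover with a C26 substrate at 2 mM). The fallback sets out from 10 and replaces the enzyme-mediated equilibrium by a kinetically controlled closure of a pre-formed acyl-CoA-like thioester. Compound 10 is converted with 2,2'-dipyridyl disulfide and PPh3 (toluene, rt) into S-(pyridin-2-yl) 26-hydroxy-22-oxohexacosanethioate F1. This is added by syringe pump to refluxing toluene (final concentration ≤ 1 mM), where the ω-hydroxyl captures the doubly activated thioester (Corey–Nicolaou). The fallback comes back to the route at 11.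

Step 2 (Wurtz homocoupling or reduction of the Grignard reagent, or sluggish coupling on the poorly soluble carboxylate salt). The fallback sets out from 4 and builds the chain by acetylide alkylation instead of a Grignard coupling. 10-Undecynoic acid is deprotonated twice (2 n-BuLi, THF/DMPU, −78 → 0 °C) to dilithium undec-10-ynoate F2, which is alkylated at the alkyne terminus with 4 (rt → 40 °C). Acidification gives 21-(3,4-dihydro-2H-pyran-6-yl)henicos-10-ynoic acid F3, whose enol ether is hydrolysed in the same 1 M HCl work-up to 26-hydroxy-22-oxohexacos-10-ynoic acid F4. Hydrogenation (H2, Pd/C, EtOAc) saturates the alkyne without touching the ketone. The fallback comes back to the route at 10.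

Step 1 (double alkylation of the dibromide, or slow alkylation of the hard vinyllithium by a bromide). The fallback sets out from 5 and forms C22–C23 by acylation instead of C21–C22 by alkylation. Compound 5 is converted with SOCl2 (cat. DMF) into 11-bromoundecanoyl chloride F5. This C-acylates lithium 3,4-dihydro-2H-pyran-6-olate F6 (δ-valerolactone, LDA, THF, −78 °C, enolate in excess) to give 3-(11-bromoundecanoyl)oxan-2-one F7. Hydrolysis and decarboxylation (2 M H2SO4, dioxane, reflux) give 15-bromo-1-hydroxypentadecan-5-one F8. Cyclodehydration (cat. TsOH, toluene, Dean–Stark) closes the enol ether. The fallback comes back to the route at 4.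

**Further compounds**
F1 | step 3 | S-(pyridin-2-yl) 26-hydroxy-22-oxohexacosanethioate | OCCCCC(=O)CCCCCCCCCCCCCCCCCCCCC(=O)Sc1ccccn1
F2 | step 2 | dilithium undec-10-ynoate (acetylide carboxylate dianion) | [Li]C#CCCCCCCCCC(=O)O[Li]
F3 | step 2 | 21-(3,4-dihydro-2H-pyran-6-yl)henicos-10-ynoic acid | OC(=O)CCCCCCCCC#CCCCCCCCCCCC1=CCCCO1
F4 | step 2 | 26-hydroxy-22-oxohexacos-10-ynoic acid | OC(=O)CCCCCCCCC#CCCCCCCCCCCC(=O)CCCCO
F5 | step 1 | 11-bromoundecanoyl chloride | ClC(=O)CCCCCCCCCCBr
F6 | step 1 | lithium 3,4-dihydro-2H-pyran-6-olate (δ-valerolactone lithium enolate) | [Li]OC1=CCCCO1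
F7 | step 1 | 3-(11-bromoundecanoyl)oxan-2-one | O=C1OCCCC1C(=O)CCCCCCCCCCBr
F8 | step 1 | 15-bromo-1-hydroxypentadecan-5-one | OCCCCC(=O)CCCCCCCCCCBr
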